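**Overview**

- **Enabling feature:** in ring C (O1-C2-C3-C4-C4a-C8a), the fully substituted carbinol carbon C3 (OH, ring B, C2) is bonded directly to the ketone carbon C4 on ring A. This alpha-ketol is the retron of a benzoin addition of a ring-A aldehyde carbon (C4) to a ring-B aryl ketone carbon (C3).
- **Cuts, in retrosynthetic order:** the two phenol masks at O5 and O4'. Then C3-C4, which opens ring C to a keto-aldehyde. Then O1-C2, which gives a salicylaldehyde and an alpha-chloro ketone. Last, the aryl-CHO bond on ring A and the C-Cl, O-Me and C3'-prenyl bonds on ring B.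
- **Forward order:** both benzene rings are bought. Ring A is formylated by directed metalation. Ring B is prenylated, capped and chlorinated. The halves are joined through the O1-C2 ether, ring C closes through C3-C4 in the penultimate step, and deprotection ends the route.
- **Stereochemistry:** the single stereocentre C3 (S) is set during ring closure by a chiral triazolylidene catalyst that selects the Re face of the ketone. No later step breaks a bond at C3.

Key step: step 9

Catalyst choice: whichever enantiomer of the aminoindanol-derived triazolium salt leads to Re-face attack and hence to (S) is taken; the sense of induction is to be determined in the first run, and the two enantiomers are equally available.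

Step 1
Reactants: 1 5-methoxyresorcinol (3,5-dihydroxyanisole)
Product: 2 1-methoxy-3,5-bis(methoxymethoxy)benzene
Conditions: MOMCl (2.5 equiv), i-Pr2NEt (3 equiv), CH2Cl2, 0 °C to rt
Reagents that add atoms: chloromethyl methyl ether (MOMCl), COCCl
Why: Routine O-alkylation of both phenols (MOM protection) installs the two chelating acetal groups that direct the metalation of the next step.

Step 2
Reactants: 2 1-methoxy-3,5-bis(methoxymethoxy)benzene
Product: 5 4-methoxy-2,6-bis(methoxymethoxy)benzaldehyde, via aryllithium 3 (not isolated), via lithium hemiaminal alkoxide 4 (not isolated)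
Conditions: n-BuLi, TMEDA, THF, 0 °C; DMF, 0 °C to rt; H2O
Reagents that add atoms: N,N-dimethylformamide (DMF), CN(C)C=O
Why: In this directed ortho-metalation and DMF formylation, the ring position flanked by two chelating OMOM groups is lithiated in preference to those next to the weaker OMe director, and adduct 4 persists until the aqueous quench, so no second addition can occur.

Step 3
Reactants: 5 4-methoxy-2,6-bis(methoxymethoxy)benzaldehyde
Product: 6 2-hydroxy-4-methoxy-6-(methoxymethoxy)benzaldehyde
Conditions: 3 M aq. HCl, THF, rt, stopped at the mono-phenol stage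
Reagents that add atoms: none
Why: In this acid hydrolysis of an aryl MOM acetal, the two MOM groups are equivalent, so either cleavage gives the same phenol, and its strong hydrogen bond to the formyl oxygen then slows the loss of the second acetal, a behaviour well established for 2,6-bis(methoxymethoxy)benzaldehydes.

Step 4
Reactants: 7 2,4-dihydroxyacetophenone; 8 prenyl bromide (1-bromo-3-methylbut-2-ene)
Product: 9 2,4-dihydroxy-3-prenylacetophenone (1-[2,4-dihydroxy-3-(3-methylbut-2-en-1-yl)phenyl]ethanone)
Conditions: aq. KOH (10 %), 0 °C to rt; chromatography
Reagents that add atoms: none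
Why: In this nuclear (C-) prenylation of an ambident phenolate, water solvates the oxygen atoms and the doubly activated C3 between them is the most nucleophilic carbon, so 9 should be the main C-alkylated product, to be separated from the C5 isomer and from O- and bis-alkylated material.

Step 5
Reactants: 9 2,4-dihydroxy-3-prenylacetophenone
Product: 10 2-hydroxy-4-(methoxymethoxy)-3-prenylacetophenone
Conditions: MOMCl (1.2 equiv), K2CO3, acetone, 0 °C to rt
Reagents that add atoms: chloromethyl methyl ether (MOMCl), COCCl
Why: This O-alkylation is site-selective because the 2-OH is held in a hydrogen bond to the acetyl oxygen and is flanked by the prenyl group, so only the free and more acidic 4-OH is protected.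

Step 6
Reactants: 10 2-hydroxy-4-(methoxymethoxy)-3-prenylacetophenone
Product: 11 2-methoxy-4-(methoxymethoxy)-3-prenylacetophenone
Conditions: MeI (3 equiv), K2CO3, DMF, 40 °C
Reagents that add atoms: iodomethane (MeI), CI
Why: Williamson methylation in a dipolar aprotic solvent with excess methyl iodide overcomes the chelation of the remaining phenol, and carbonate is too weak to enolise the ketone.

Step 7
Reactants: 11 2-methoxy-4-(methoxymethoxy)-3-prenylacetophenone
Product: 13 2-chloro-1-[2-methoxy-4-(methoxymethoxy)-3-(3-methylbut-2-en-1-yl)phenyl]ethanone, via lithium enolate 12 (not isolated)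
Conditions: LDA (commercial solution, 1.1 equiv), THF, -78 °C; cannulated into TsCl (1.3 equiv), THF, -78 to 0 °C
Reagents that add atoms: p-toluenesulfonyl chloride (TsCl), Cc1ccc(cc1)S(=O)(=O)Cl
Why: Kinetic deprotonation at the only enolisable carbon and chlorine transfer from the sulfonyl chloride to the lithium enolate (electrophilic alpha-chlorination of a ketone enolate) need neither free halogen nor acid, so the prenyl alkene and the MOM acetal stay intact, and inverse addition keeps proton exchange and a second chlorination low.

Step 8
Reactants: 6 2-hydroxy-4-methoxy-6-(methoxymethoxy)benzaldehyde; 13 alpha-chloro ketone of ring B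
Product: 15 4-methoxy-2-{2-[2-methoxy-4-(methoxymethoxy)-3-(3-methylbut-2-en-1-yl)phenyl]-2-oxoethoxy}-6-(methoxymethoxy)benzaldehyde, via iodo ketone 14 (not isolated)
Conditions: K2CO3 (1.5 equiv), KI (10 mol %), DMF, 0 °C to rt
Reagents that add atoms: none
Why: In this Williamson ether synthesis with Finkelstein catalysis, the activated alpha-halo ketone reacts with the phenolate at room temperature, where the weak base and the electron-rich hindered aldehyde should keep the ether from going on to a benzofuran by Rap-Stoermer condensation.

Step 9
Reactants: 15 keto-aldehyde ether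
Product: 17 (3S)-3-hydroxy-7-methoxy-5-(methoxymethoxy)-3-[2-methoxy-4-(methoxymethoxy)-3-(3-methylbut-2-en-1-yl)phenyl]chroman-4-one, via Breslow enaminol 16 (not isolated)
Conditions: cis-2-(pentafluorophenyl)-5a,10b-dihydro-4H,6H-indeno[2,1-b][1,2,4]triazolo[4,3-d][1,4]oxazin-2-ium tetrafluoroborate (15 mol %, the enantiomer that gives the (S)-ketol), Et3N (15 mol %), toluene, rt, Ar
Reagents that add atoms: none
Why: Et3N frees the triazolylidene, which adds to the non-enolisable formyl group of 15; a proton shift gives the Breslow enaminol 16, whose nucleophilic carbon (future C4) attacks the tethered aryl ketone carbon (future C3), and proton transfer with loss of the carbene uncovers the C4 ketone beside the new tertiary alcohol. The closest known reaction type is the enantioselective carbene-catalysed intramolecular crossed aldehyde-ketone benzoin reaction of 2-(2-oxoethoxy)benzaldehydes, which delivers 3-substituted 3-hydroxychroman-4-ones. The one ring formed, the dihydropyranone O1-C2-C3-C4-C4a-C8a, closes in the 6-exo-trig mode because the attacked C=O bond stays outside the ring. The one new stereocentre, C3, is controlled by the catalyst alone: the fused indane wall blocks one face of the planar enaminol and the hydrogen bond from the enol O-H to the ketone oxygen orients the acceptor, so that the Re face of the ketone (O > C2 > aryl) is attacked, which corresponds to (S). Donor-acceptor chemoselectivity is secured by the substrate, since only the aldehyde can form the acyl-anion equivalent, the ketone is the only electrophile that a six-membered transition state can reach, and the out-of-plane twist forced on the ketone by the 2'-methoxy group keeps it electrophilic in spite of the para oxygen. The competing base-induced aldol condensation of the C2 methylene onto the aldehyde is kept down by the electron-poor N-aryl group, which lets a catalytic amount of a weak amine base suffice, and by the masked 5-oxygen, which also prevents a chelated phenolate from switching the aldehyde off.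

Step 10
Reactants: 17 bis-MOM (S)-3-hydroxyisoflavanone
Product: 18 (3S)-3,5-dihydroxy-3-[4-hydroxy-2-methoxy-3-(3-methylbut-2-en-1-yl)phenyl]-7-methoxychroman-4-one (target)
Conditions: HCl (1.25 M in MeOH), MeOH/CH2Cl2, 0 °C to rt, monitored closely
Reagents that add atoms: none
Why: Acid-catalysed transacetalisation of both aryl MOM ethers to methanol is the standard deprotection of prenylated polyphenols, and in dilute acid at or below room temperature C3 should keep its (S) configuration because its cation would sit next to the C4 carbonyl, while the trisubstituted alkene is protonated far more slowly than the acetals.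

**Compound list**

1 | 5-methoxyresorcinol | COc1cc(O)cc(O)c1 | starting material
2 | 1-methoxy-3,5-bis(methoxymethoxy)benzene | COCOc1cc(OC)cc(OCOC)c1 | intermediate
3 | [4-methoxy-2,6-bis(methoxymethoxy)phenyl]lithium | [Li]c1c(OCOC)cc(OC)cc1OCOC | intermediate
4 | lithium (dimethylamino)[4-methoxy-2,6-bis(methoxymethoxy)phenyl]methanolate | [Li]OC(N(C)C)c1c(OCOC)cc(OC)cc1OCOC | intermediate
5 | 4-methoxy-2,6-bis(methoxymethoxy)benzaldehyde | O=Cc1c(OCOC)cc(OC)cc1OCOC | intermediate
6 | 2-hydroxy-4-methoxy-6-(methoxymethoxy)benzaldehyde | COCOc1cc(OC)cc(O)c1C=O | intermediate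
7 | 2,4-dihydroxyacetophenone | CC(=O)c1ccc(O)cc1O | starting material
8 | prenyl bromide | CC(C)=CCBr | starting material
9 | 2,4-dihydroxy-3-prenylacetophenone | CC(=O)c1ccc(O)c(CC=C(C)C)c1O | intermediate
10 | 2-hydroxy-4-(methoxymethoxy)-3-prenylacetophenone | CC(=O)c1ccc(OCOC)c(CC=C(C)C)c1O | intermediate
11 | 2-methoxy-4-(methoxymethoxy)-3-prenylacetophenone | CC(=O)c1ccc(OCOC)c(CC=C(C)C)c1OC | intermediate
12 | lithium enolate of 11 | [Li]OC(=C)c1ccc(OCOC)c(CC=C(C)C)c1OC | intermediate
13 | 2-chloro-1-[2-methoxy-4-(methoxymethoxy)-3-prenylphenyl]ethanone | O=C(CCl)c1ccc(OCOC)c(CC=C(C)C)c1OC | intermediate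
14 | 2-iodo-1-[2-methoxy-4-(methoxymethoxy)-3-prenylphenyl]ethanone | O=C(CI)c1ccc(OCOC)c(CC=C(C)C)c1OC | intermediate
15 | keto-aldehyde ether (cyclisation substrate) | O=Cc1c(OCOC)cc(OC)cc1OCC(=O)c1ccc(OCOC)c(CC=C(C)C)c1OC | intermediate
16 | Breslow enaminol from 15 and the triazolylidene (catalyst stereochemistry not shown) | OC(=C1N(c2c(F)c(F)c(F)c(F)c2F)N=C2COC3Cc4ccccc4C3N12)c1c(OCOC)cc(OC)cc1OCC(=O)c1ccc(OCOC)c(CC=C(C)C)c1OC | intermediate
17 | (3S)-3-hydroxy-7-methoxy-5-(methoxymethoxy)-3-[2-methoxy-4-(methoxymethoxy)-3-prenylphenyl]chroman-4-one | COc1cc(OCOC)c2c(c1)OC[C@@](O)(c1ccc(OCOC)c(CC=C(C)C)c1OC)C2=O | intermediate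
18 | (3S)-3,5-dihydroxy-3-(4-hydroxy-2-methoxy-3-prenylphenyl)-7-methoxychroman-4-one | COc1cc(O)c2c(c1)OC[C@@](O)(c1ccc(O)c(CC=C(C)C)c1OC)C2=O | target

Total step count: 10. Longest linear sequence: 7 steps (steps 4 to 10, from 7). The ring-A branch (steps 1 to 3) joins at step 8.

**Steps most likely to fail**

**1. Step 9.**
- Risk: the bulky chiral carbene may add only sluggishly to the electron-rich, doubly ortho-substituted aldehyde. Discrimination between the ketone faces may be insufficient with the ortho-substituted ring B. Reversibility of the addition may erode the enantiomeric purity. Base-induced aldol condensation may take over if the carbene pathway is slow.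
- Fallback (resolution in place of asymmetric catalysis): setting out from 15, the ring would be closed with a small achiral carbene, which meets far less steric resistance. It is generated from 3-benzyl-5-(2-hydroxyethyl)-4-methylthiazolium chloride and Et3N in THF or t-BuOH. This gives the racemic bis-MOM 3-hydroxyisoflavanone F1. Preparative chromatography on a polysaccharide-based chiral stationary phase would then separate the (S)-enantiomer, which is 17 and rejoins the route there, from the (3R)-bis-MOM 3-hydroxyisoflavanone F2, which is set aside.

**2. Step 10.**
- Risk: before the less labile ring-B MOM group has gone, the acid may ionise the tertiary benzylic carbinol. This is helped by the freed para-hydroxyl and leads to loss of configuration, solvolysis or dehydration across C2-C3. The liberated 4'-phenol may also add to the protonated prenyl alkene.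
- Fallback (different protecting-group design): setting out from 9, the 4-OH would be capped with allyl bromide and K2CO3 in acetone to give 4-allyloxy-2-hydroxy-3-prenylacetophenone F3. Methylation as in step 6 gives 4-allyloxy-2-methoxy-3-prenylacetophenone F4. Enolate chlorination as in step 7 gives the allyl-protected chloro ketone F5. Ether formation with 6 as in step 8 gives the allyl-protected keto-aldehyde F6. Carbene-catalysed closure as in step 9 gives the (S)-5-O-MOM 4'-O-allyl ketol F7.
- The only acid-labile mask left is then the 5-O-MOM group, which lies peri to the C4 carbonyl and is the more labile of the two. Brief treatment with dilute methanolic HCl at 0 °C removes it while O4' is still alkylated. No phenol then sits next to the prenyl group and no para-hydroxyl assists ionisation at C3. The product is the (S)-5-hydroxy 4'-O-allyl ketol F8. Neutral Tsuji-Trost deallylation (Pd(PPh3)4 cat., morpholine, THF, rt) then comes back to the route at 18.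

**3. Step 4.**
- Risk: poor site selectivity of the ambident phenolate (C3 against C5 and oxygen) and over-alkylation may leave little of the wanted isomer and a difficult separation.
- Fallback (the site is fixed by a carbon-halogen bond and the prenyl group comes by cross-coupling): setting out from 7, iodination between the two hydroxyls (I2, HIO3, aq. EtOH) gives 2,4-dihydroxy-3-iodoacetophenone F9. Selective MOM protection as in step 5 gives 2-hydroxy-3-iodo-4-(methoxymethoxy)acetophenone F10. Methylation as in step 6 gives 3-iodo-2-methoxy-4-(methoxymethoxy)acetophenone F11. Stille coupling with commercial tributyl(3-methylbut-2-en-1-yl)stannane (Pd2(dba)3, AsPh3, CuI, DMF, 60 °C) comes back to the route at 11.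

**Further compounds**

F1 | step 9 | racemic bis-MOM 3-hydroxyisoflavanone | COc1cc(OCOC)c2c(c1)OCC(O)(c1ccc(OCOC)c(CC=C(C)C)c1OC)C2=O
F2 | step 9 | (3R)-bis-MOM 3-hydroxyisoflavanone | COc1cc(OCOC)c2c(c1)OC[C@](O)(c1ccc(OCOC)c(CC=C(C)C)c1OC)C2=O
F3 | step 10 | 4-allyloxy-2-hydroxy-3-prenylacetophenone | CC(=O)c1ccc(OCC=C)c(CC=C(C)C)c1O
F4 | step 10 | 4-allyloxy-2-methoxy-3-prenylacetophenone | CC(=O)c1ccc(OCC=C)c(CC=C(C)C)c1OC
F5 | step 10 | allyl-protected chloro ketone | O=C(CCl)c1ccc(OCC=C)c(CC=C(C)C)c1OC
F6 | step 10 | allyl-protected keto-aldehyde | O=Cc1c(OCOC)cc(OC)cc1OCC(=O)c1ccc(OCC=C)c(CC=C(C)C)c1OC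
F7 | step 10 | (S)-5-O-MOM 4'-O-allyl ketol | COc1cc(OCOC)c2c(c1)OC[C@@](O)(c1ccc(OCC=C)c(CC=C(C)C)c1OC)C2=O
F8 | step 10 | (S)-5-hydroxy 4'-O-allyl ketol | COc1cc(O)c2c(c1)OC[C@@](O)(c1ccc(OCC=C)c(CC=C(C)C)c1OC)C2=O
F9 | step 4 | 2,4-dihydroxy-3-iodoacetophenone | CC(=O)c1ccc(O)c(I)c1O
F10 | step 4 | 2-hydroxy-3-iodo-4-(methoxymethoxy)acetophenone | CC(=O)c1ccc(OCOC)c(I)c1O
F11 | step 4 | 3-iodo-2-methoxy-4-(methoxymethoxy)acetophenone | CC(=O)c1ccc(OCOC)c(I)c1OC
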